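**Retrosynthetic overview**

1. Laxiflorin is traced back to a fully protected (2S)-flavanone by acid removal of three MOM groups and one silyl group. The prenyl group comes from an allyl group by cross-metathesis, and the C4 ketone from the C4 methylene of a (2S)-flavan by DDQ/water followed by Dess–Martin oxidation.
2. The strategy rests on ring C, the only ring that is made. Its O1–C8a–C4a–C4 atoms are the heterodiene of an ortho-quinone methide on ring A, and C2–C3 is the vinyl group of the ring-B styrene. A chiral phosphoric acid joins them through O1–C2 and C3–C4, closing the pyran ring and setting C2, the only stereocentre.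
3. Two spectator groups differ from the final substitution during the key step. The styrene is used with its 4-hydroxyl free, as a second hydrogen-bond contact for the phosphate, and is MOM-protected directly afterwards. The C8 chain is carried as allyl until the ketone is in place, because a prenyl CH2 on this ring would be the best hydride donor toward DDQ and a prenyl group beside a free phenol is acid-sensitive.
4. The quinone methide precursor, a hexasubstituted 2-(hydroxymethyl)phenol, is built from phloroglucinol: bis-MOM ether, aryl silyl ether, then a single lithiation between the MOM groups (ethylene oxide), which avoids metalation next to the silyl ether. O-allylation/Claisen rearrangement and ortho-formylation/reduction then place allyl and CH2OH on the two carbons flanking the free hydroxyl by construction.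

Key step: step 8

Assumption: the sense of induction of the phosphoric acid cannot be predicted for this substrate pair; both catalyst antipodes are available and the one found to give the 2S flavan is used.

**Route**

Step 1
Reactants: 1 phloroglucinol
Product: 2 3,5-bis(methoxymethoxy)phenol
Conditions: MOMCl (2.0 equiv), i-Pr2NEt, CH2Cl2–DMF, 0 °C→rt; chromatography (mono- and tris-ethers recycled)
Reagents that add atoms: chloromethyl methyl ether (MOMCl), COCCl
Why: O-alkylation (Williamson type) of the C3-symmetric triphenol with two equivalents of MOMCl should give the bis-ether as the main component of a statistical mixture separable by polarity, leaving the one hydroxyl that becomes O1.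

Step 2
Reactants: 2 3,5-bis(methoxymethoxy)phenol
Product: 3 tert-butyl[3,5-bis(methoxymethoxy)phenoxy]dimethylsilane
Conditions: TBSCl, imidazole, DMF, rt
Reagents that add atoms: tert-butyldimethylsilyl chloride (TBSCl), CC(C)(C)[Si](C)(C)Cl
Why: Routine phenol silylation; the bulky, poorly coordinating silyl ether marks the future O1 oxygen and does not direct metalation.

Step 3
Reactants: 3 tert-butyl[3,5-bis(methoxymethoxy)phenoxy]dimethylsilane; 4 ethylene oxide
Product: 7 tert-butyl{2-[4-(tert-butyldimethylsilyloxy)-2,6-bis(methoxymethoxy)phenyl]ethoxy}dimethylsilane, via aryllithium 5 (not isolated), via lithium alkoxide 6 (not isolated)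
Conditions: n-BuLi, THF, 0 °C; ethylene oxide, −78 °C→rt; then TBSCl, DMPU, rt
Reagents that add atoms: tert-butyldimethylsilyl chloride (TBSCl), CC(C)(C)[Si](C)(C)Cl
Why: Directed ortho-metalation should occur at the only carbon flanked by two MOM ethers (it is para to the silyl ether, so anionic O-to-C silyl migration cannot occur), the aryllithium opens ethylene oxide, and the primary alkoxide is silylated in the same flask.

Step 4
Reactants: 7 tert-butyl{2-[4-(tert-butyldimethylsilyloxy)-2,6-bis(methoxymethoxy)phenyl]ethoxy}dimethylsilane; 8 allyl bromide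
Product: 10 {2-[4-(allyloxy)-2,6-bis(methoxymethoxy)phenyl]ethoxy}(tert-butyl)dimethylsilane, via caesium phenoxide 9 (not isolated)
Conditions: Cs2CO3, DMF–H2O (10:1), rt; then allyl bromide, rt
Reagents that add atoms: none
Why: Carbonate in wet DMF cleaves the aryl silyl ether selectively over the primary alkyl silyl ether, and the caesium phenoxide is then O-allylated (Williamson ether synthesis).

Step 5
Reactants: 10 {2-[4-(allyloxy)-2,6-bis(methoxymethoxy)phenyl]ethoxy}(tert-butyl)dimethylsilane
Product: 11 2-allyl-4-[2-(tert-butyldimethylsilyloxy)ethyl]-3,5-bis(methoxymethoxy)phenol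
Conditions: N,N-diethylaniline, 190 °C
Reagents that add atoms: none
Why: Aromatic Claisen rearrangement; the two ortho carbons of the symmetrical ether are equivalent, so a single ortho-allylphenol should form, with the allyl group necessarily next to the free hydroxyl.

Step 6
Reactants: 11 2-allyl-4-[2-(tert-butyldimethylsilyloxy)ethyl]-3,5-bis(methoxymethoxy)phenol; 12 paraformaldehyde
Product: 13 3-allyl-5-[2-(tert-butyldimethylsilyloxy)ethyl]-2-hydroxy-4,6-bis(methoxymethoxy)benzaldehyde
Conditions: MgCl2, Et3N, (CH2O)n, THF, reflux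
Reagents that add atoms: none
Why: Magnesium-phenoxide-directed ortho-formylation (Casnati–Skattebøl type) is specific for a position ortho to the free hydroxyl, and only one such position is left.

Step 7
Reactants: 13 3-allyl-5-[2-(tert-butyldimethylsilyloxy)ethyl]-2-hydroxy-4,6-bis(methoxymethoxy)benzaldehyde
Product: 14 2-allyl-4-[2-(tert-butyldimethylsilyloxy)ethyl]-6-(hydroxymethyl)-3,5-bis(methoxymethoxy)phenol
Conditions: NaBH4, MeOH–THF, 0 °C; neutral work-up, used crude
Reagents that add atoms: none
Why: Borohydride reduction of the aldehyde at low temperature should give the 2-(hydroxymethyl)phenol, which is acid-sensitive (it is the quinone methide precursor) and is therefore not chromatographed.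

Step 8
Reactants: 14 2-allyl-4-[2-(tert-butyldimethylsilyloxy)ethyl]-6-(hydroxymethyl)-3,5-bis(methoxymethoxy)phenol; 15 2-methoxy-4-vinylphenol
Product: 18 4-{(2S)-8-allyl-6-[2-(tert-butyldimethylsilyloxy)ethyl]-5,7-bis(methoxymethoxy)chroman-2-yl}-2-methoxyphenol, via ortho-quinone methide 16 (not isolated), via para-quinone methide adduct 17 (not isolated)
Conditions: TRIP phosphoric acid (10 mol %; antipode that gives 2S), 15 (2.5 equiv), 5 Å MS, toluene, −20 °C→rt
Reagents that add atoms: none
Why: Proposed new method: the phosphoric acid ionises the very electron-rich benzylic alcohol of 14 (only one phenol is free, so only one quinone methide can form) to give 16, which it holds by a hydrogen bond to the carbonyl oxygen while its P=O oxygen binds the free 4-hydroxyl of 15; the vinyl terminus then adds to the unsubstituted methide carbon (C3–C4) to give 17, and the A-ring phenol adds to the exocyclic carbon of 17 (O1–C2) while both partners of this oxa-1,6-addition are still bound to the phosphate. The closest known reaction types are the chiral-phosphoric-acid-catalysed [4+2] annulations of ortho-quinone methides with ortho-hydroxystyrenes and the phosphoric-acid-catalysed inverse-demand aza-Diels–Alder (Povarov) reactions of para-hydroxystyrenes of the isoeugenol type, in which the phenolic hydroxyl of the alkene is likewise the second binding point; not yet shown are a quinone methide with an unsubstituted terminus and a cycloadduct whose only stereocentre is C2. The pyran ring is closed as a formal inverse-demand hetero-[4+2] annulation, in its stepwise form a 6-exo-trig oxa-conjugate addition. C2 is the only new stereocentre and is controlled by the chiral phosphate alone, since the substrates are achiral and the methide carbon carries no substituent; the catalyst antipode is chosen accordingly. The regiochemistry (benzylic carbon to O1, terminal carbon to C4) follows from the polarisation of the para-hydroxystyrene, and chemoselectivity is secured by the fully substituted A ring (no C-alkylative self-condensation), by the low nucleophilicity of the terminal allyl group and by an excess of 15, which outpaces dimerisation of 16.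

Step 9
Reactants: 18 4-{(2S)-8-allyl-6-[2-(tert-butyldimethylsilyloxy)ethyl]-5,7-bis(methoxymethoxy)chroman-2-yl}-2-methoxyphenol
Product: 19 (2S)-8-allyl-6-[2-(tert-butyldimethylsilyloxy)ethyl]-2-[3-methoxy-4-(methoxymethoxy)phenyl]-5,7-bis(methoxymethoxy)chroman
Conditions: MOMCl, i-Pr2NEt, CH2Cl2, 0 °C→rt
Reagents that add atoms: chloromethyl methyl ether (MOMCl), COCCl
Why: Standard MOM protection of the only free hydroxyl, needed because a free 4-hydroxyphenyl group at C2 would be oxidised by DDQ to a para-quinone methide in the next step.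

Step 10
Reactants: 19 (2S)-8-allyl-6-[2-(tert-butyldimethylsilyloxy)ethyl]-2-[3-methoxy-4-(methoxymethoxy)phenyl]-5,7-bis(methoxymethoxy)chroman
Product: 20 (2S)-8-allyl-6-[2-(tert-butyldimethylsilyloxy)ethyl]-2-[3-methoxy-4-(methoxymethoxy)phenyl]-5,7-bis(methoxymethoxy)chroman-4-ol (mixture of C4 epimers)
Conditions: DDQ (1.2 equiv), CH2Cl2–pH 7 buffer, 0 °C
Reagents that add atoms: water, O
Why: DDQ benzylic oxidation of a flavan at C4: hydride should be abstracted from the pseudo-axial C4–H bond, which the ring holds parallel to the π-system of the tri-oxygenated A ring, and water traps the cation, whereas the acyclic benzylic CH2 groups are turned out of conjugation by their two ortho substituents and the terminal allyl group adds little stabilisation; the new C4 carbinol centre forms without control and is removed in step 11.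

Step 11
Reactants: 20 (2S)-8-allyl-6-[2-(tert-butyldimethylsilyloxy)ethyl]-2-[3-methoxy-4-(methoxymethoxy)phenyl]-5,7-bis(methoxymethoxy)chroman-4-ol
Product: 21 (2S)-8-allyl-6-[2-(tert-butyldimethylsilyloxy)ethyl]-2-[3-methoxy-4-(methoxymethoxy)phenyl]-5,7-bis(methoxymethoxy)chroman-4-one
Conditions: Dess–Martin periodinane, NaHCO3, CH2Cl2, 0 °C→rt
Reagents that add atoms: none
Why: Dess–Martin oxidation of the benzylic alcohol under bicarbonate buffer should give the ketone and erase the C4 centre, while C2 is untouched because ring opening to the chalcone needs base.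

Step 12
Reactants: 21 (2S)-8-allyl-6-[2-(tert-butyldimethylsilyloxy)ethyl]-2-[3-methoxy-4-(methoxymethoxy)phenyl]-5,7-bis(methoxymethoxy)chroman-4-one; 22 2-methyl-2-butene
Product: 23 (2S)-6-[2-(tert-butyldimethylsilyloxy)ethyl]-2-[3-methoxy-4-(methoxymethoxy)phenyl]-5,7-bis(methoxymethoxy)-8-(3-methylbut-2-en-1-yl)chroman-4-one
Conditions: Grubbs second-generation catalyst (5 mol %), 2-methyl-2-butene (co-solvent), CH2Cl2, 40 °C
Reagents that add atoms: none
Why: Olefin cross-metathesis of the terminal allyl group with 2-methyl-2-butene should give the trisubstituted prenyl alkene with propene as volatile co-product; ketone, acetals and silyl ether are inert to the ruthenium carbene.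

Step 13
Reactants: 23 (2S)-6-[2-(tert-butyldimethylsilyloxy)ethyl]-2-[3-methoxy-4-(methoxymethoxy)phenyl]-5,7-bis(methoxymethoxy)-8-(3-methylbut-2-en-1-yl)chroman-4-one
Product: 24 laxiflorin, (2S)-5,7-dihydroxy-2-(4-hydroxy-3-methoxyphenyl)-6-(2-hydroxyethyl)-8-(3-methylbut-2-en-1-yl)chroman-4-one
Conditions: 1 M HCl, MeOH, rt→40 °C
Reagents that add atoms: none
Why: Acid-catalysed transacetalisation of the three aryl MOM ethers and methanolysis of the primary silyl ether should release the four hydroxyls; the flavanone C2 centre is stable to dilute acid, and the mild temperature spares the prenyl group.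

**Compound list**

1 | phloroglucinol | Oc1cc(O)cc(O)c1 | starting material
2 | 3,5-bis(methoxymethoxy)phenol | COCOc1cc(O)cc(OCOC)c1 | intermediate
3 | tert-butyl[3,5-bis(methoxymethoxy)phenoxy]dimethylsilane | COCOc1cc(O[Si](C)(C)C(C)(C)C)cc(OCOC)c1 | intermediate
4 | ethylene oxide | C1CO1 | starting material
5 | [4-(tert-butyldimethylsilyloxy)-2,6-bis(methoxymethoxy)phenyl]lithium (not isolated) | [Li]c1c(OCOC)cc(O[Si](C)(C)C(C)(C)C)cc1OCOC | intermediate
6 | lithium 2-[4-(tert-butyldimethylsilyloxy)-2,6-bis(methoxymethoxy)phenyl]ethoxide (not isolated) | [Li+].[O-]CCc1c(OCOC)cc(O[Si](C)(C)C(C)(C)C)cc1OCOC | intermediate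
7 | tert-butyl{2-[4-(tert-butyldimethylsilyloxy)-2,6-bis(methoxymethoxy)phenyl]ethoxy}dimethylsilane | CC(C)(C)[Si](C)(C)OCCc1c(OCOC)cc(O[Si](C)(C)C(C)(C)C)cc1OCOC | intermediate
8 | allyl bromide | C=CCBr | starting material
9 | caesium 4-[2-(tert-butyldimethylsilyloxy)ethyl]-3,5-bis(methoxymethoxy)phenoxide (not isolated) | [Cs+].[O-]c1cc(OCOC)c(CCO[Si](C)(C)C(C)(C)C)c(OCOC)c1 | intermediate
10 | {2-[4-(allyloxy)-2,6-bis(methoxymethoxy)phenyl]ethoxy}(tert-butyl)dimethylsilane | C=CCOc1cc(OCOC)c(CCO[Si](C)(C)C(C)(C)C)c(OCOC)c1 | intermediate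
11 | 2-allyl-4-[2-(tert-butyldimethylsilyloxy)ethyl]-3,5-bis(methoxymethoxy)phenol | C=CCc1c(O)cc(OCOC)c(CCO[Si](C)(C)C(C)(C)C)c1OCOC | intermediate
12 | paraformaldehyde (formaldehyde source) | C=O | starting material
13 | 3-allyl-5-[2-(tert-butyldimethylsilyloxy)ethyl]-2-hydroxy-4,6-bis(methoxymethoxy)benzaldehyde | C=CCc1c(O)c(C=O)c(OCOC)c(CCO[Si](C)(C)C(C)(C)C)c1OCOC | intermediate
14 | 2-allyl-4-[2-(tert-butyldimethylsilyloxy)ethyl]-6-(hydroxymethyl)-3,5-bis(methoxymethoxy)phenol | C=CCc1c(O)c(CO)c(OCOC)c(CCO[Si](C)(C)C(C)(C)C)c1OCOC | intermediate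
15 | 2-methoxy-4-vinylphenol | C=Cc1ccc(O)c(OC)c1 | starting material
16 | 2-allyl-4-[2-(tert-butyldimethylsilyloxy)ethyl]-3,5-bis(methoxymethoxy)-6-methylidenecyclohexa-2,4-dien-1-one (not isolated) | C=CCC1=C(OCOC)C(CCO[Si](C)(C)C(C)(C)C)=C(OCOC)C(=C)C1=O | intermediate
17 | 2-allyl-4-[2-(tert-butyldimethylsilyloxy)ethyl]-6-[3-(3-methoxy-4-oxocyclohexa-2,5-dien-1-ylidene)propyl]-3,5-bis(methoxymethoxy)phenol (not isolated) | C=CCc1c(O)c(CCC=C2C=CC(=O)C(OC)=C2)c(OCOC)c(CCO[Si](C)(C)C(C)(C)C)c1OCOC | intermediate
18 | 4-{(2S)-8-allyl-6-[2-(tert-butyldimethylsilyloxy)ethyl]-5,7-bis(methoxymethoxy)chroman-2-yl}-2-methoxyphenol | COc1cc([C@@H]2CCc3c(OCOC)c(CCO[Si](C)(C)C(C)(C)C)c(OCOC)c(CC=C)c3O2)ccc1O | intermediate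
19 | (2S)-8-allyl-6-[2-(tert-butyldimethylsilyloxy)ethyl]-2-[3-methoxy-4-(methoxymethoxy)phenyl]-5,7-bis(methoxymethoxy)chroman | COc1cc([C@@H]2CCc3c(OCOC)c(CCO[Si](C)(C)C(C)(C)C)c(OCOC)c(CC=C)c3O2)ccc1OCOC | intermediate
20 | (2S)-8-allyl-6-[2-(tert-butyldimethylsilyloxy)ethyl]-2-[3-methoxy-4-(methoxymethoxy)phenyl]-5,7-bis(methoxymethoxy)chroman-4-ol, C4 epimers | COc1cc([C@@H]2CC(O)c3c(OCOC)c(CCO[Si](C)(C)C(C)(C)C)c(OCOC)c(CC=C)c3O2)ccc1OCOC | intermediate
21 | (2S)-8-allyl-6-[2-(tert-butyldimethylsilyloxy)ethyl]-2-[3-methoxy-4-(methoxymethoxy)phenyl]-5,7-bis(methoxymethoxy)chroman-4-one | COc1cc([C@@H]2CC(=O)c3c(OCOC)c(CCO[Si](C)(C)C(C)(C)C)c(OCOC)c(CC=C)c3O2)ccc1OCOC | intermediate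
22 | 2-methyl-2-butene | CC=C(C)C | starting material
23 | (2S)-6-[2-(tert-butyldimethylsilyloxy)ethyl]-2-[3-methoxy-4-(methoxymethoxy)phenyl]-5,7-bis(methoxymethoxy)-8-(3-methylbut-2-en-1-yl)chroman-4-one | COc1cc([C@@H]2CC(=O)c3c(OCOC)c(CCO[Si](C)(C)C(C)(C)C)c(OCOC)c(CC=C(C)C)c3O2)ccc1OCOC | intermediate
24 | laxiflorin, (2S)-5,7-dihydroxy-2-(4-hydroxy-3-methoxyphenyl)-6-(2-hydroxyethyl)-8-(3-methylbut-2-en-1-yl)chroman-4-one | COc1cc([C@@H]2CC(=O)c3c(O)c(CCO)c(O)c(CC=C(C)C)c3O2)ccc1O | target

**Step count and risks**

Total step count: 13. Longest linear sequence: 13 steps (1 to 24); 4, 8, 12, 15 and 22 are bought and used as such.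

Steps most likely to fail:

1. Step 8 (the proposed new method). The phosphate may discriminate poorly between the two faces in the ring-closing C–O bond formation. The quinone methide may also be lost to dimerisation or to C-alkylation of the guaiacol ring before the styrene captures it. Fallback, from 14 and 15, back at 21: the two components are combined without chiral control, by heating in toluene or with diphenyl phosphate, both known ways to run the quinone methide/styrene hetero-Diels–Alder reaction. This should give the racemic flavan phenol F1. MOM protection then gives the racemic protected flavan F2, and the DDQ/water and Dess–Martin oxidations of steps 10 and 11 give the racemic flavan-4-ol F3 and the racemic flavanone F4. F4 is resolved kinetically by Noyori transfer hydrogenation (RuCl(p-cymene)[(R,R)-TsDPEN], HCO2H–Et3N). By the usual sense of this catalyst, the 2R ketone should be reduced from the face anti to the aryl group to the 2,4-cis alcohol, the (2R,4R)-flavan-4-ol F5, which is separated. The unreacted 2S ketone is 21, where the route is rejoined.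

2. Step 10. Hydride abstraction may occur at a benzylic position other than C4 (the allyl CH2 on C8, the C6 side chain, or C2–H). The C4 cation may also lose a proton to give the flav-3-ene, which is oxidised further to the flavylium ion. Fallback, from 13, back at 21: the carbonyl is brought in with an acetophenone instead of by C–H oxidation. Addition of MeMgBr to 13 should give the 1-arylethanol F6, and MnO2 oxidation the 2-hydroxyacetophenone F7. Claisen–Schmidt condensation (KOH, EtOH) with 3-methoxy-4-(methoxymethoxy)benzaldehyde F8, made from vanillin and MOMCl, should give the 2'-hydroxychalcone F9. Cyclisation of F9 with NaOAc in hot ethanol, through the only free phenol, gives the racemic flavanone F4 of the first fallback. F4 is resolved by the same transfer hydrogenation to reach 21.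

3. Step 13. While the MOM groups are cleaved, the prenyl alkene may cyclise onto the liberated 7-hydroxyl to form a 2,2-dimethylchroman, or may add HCl or methanol. Fallback, from 21, back at 24: the order of the last two operations is reversed. Compound 21, whose terminal allyl group is inert to dilute acid, is deprotected with HCl in methanol to the (2S)-8-allyl-5,7-dihydroxy-2-(4-hydroxy-3-methoxyphenyl)-6-(2-hydroxyethyl)chroman-4-one F10. Cross-metathesis of F10 with 22 (Grubbs second-generation catalyst, which tolerates free phenols and alcohols) then gives 24 without exposing the prenyl group to acid.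

**Further compounds**

F1 | step 8 | racemic 4-{8-allyl-6-[2-(tert-butyldimethylsilyloxy)ethyl]-5,7-bis(methoxymethoxy)chroman-2-yl}-2-methoxyphenol | COc1cc(C2CCc3c(OCOC)c(CCO[Si](C)(C)C(C)(C)C)c(OCOC)c(CC=C)c3O2)ccc1O
F2 | step 8 | racemic 8-allyl-6-[2-(tert-butyldimethylsilyloxy)ethyl]-2-[3-methoxy-4-(methoxymethoxy)phenyl]-5,7-bis(methoxymethoxy)chroman | COc1cc(C2CCc3c(OCOC)c(CCO[Si](C)(C)C(C)(C)C)c(OCOC)c(CC=C)c3O2)ccc1OCOC
F3 | step 8 | racemic 8-allyl-6-[2-(tert-butyldimethylsilyloxy)ethyl]-2-[3-methoxy-4-(methoxymethoxy)phenyl]-5,7-bis(methoxymethoxy)chroman-4-ol, C4 epimers | COc1cc(C2CC(O)c3c(OCOC)c(CCO[Si](C)(C)C(C)(C)C)c(OCOC)c(CC=C)c3O2)ccc1OCOC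
F4 | step 8 | racemic 8-allyl-6-[2-(tert-butyldimethylsilyloxy)ethyl]-2-[3-methoxy-4-(methoxymethoxy)phenyl]-5,7-bis(methoxymethoxy)chroman-4-one | COc1cc(C2CC(=O)c3c(OCOC)c(CCO[Si](C)(C)C(C)(C)C)c(OCOC)c(CC=C)c3O2)ccc1OCOC
F5 | step 8 | (2R,4R)-8-allyl-6-[2-(tert-butyldimethylsilyloxy)ethyl]-2-[3-methoxy-4-(methoxymethoxy)phenyl]-5,7-bis(methoxymethoxy)chroman-4-ol (2,4-cis) | COc1cc([C@H]2C[C@@H](O)c3c(OCOC)c(CCO[Si](C)(C)C(C)(C)C)c(OCOC)c(CC=C)c3O2)ccc1OCOC
F6 | step 10 | 1-{3-allyl-5-[2-(tert-butyldimethylsilyloxy)ethyl]-2-hydroxy-4,6-bis(methoxymethoxy)phenyl}ethanol (racemic) | C=CCc1c(O)c(C(C)O)c(OCOC)c(CCO[Si](C)(C)C(C)(C)C)c1OCOC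
F7 | step 10 | 1-{3-allyl-5-[2-(tert-butyldimethylsilyloxy)ethyl]-2-hydroxy-4,6-bis(methoxymethoxy)phenyl}ethanone | C=CCc1c(O)c(C(C)=O)c(OCOC)c(CCO[Si](C)(C)C(C)(C)C)c1OCOC
F8 | step 10 | 3-methoxy-4-(methoxymethoxy)benzaldehyde | COCOc1ccc(C=O)cc1OC
F9 | step 10 | (E)-1-{3-allyl-5-[2-(tert-butyldimethylsilyloxy)ethyl]-2-hydroxy-4,6-bis(methoxymethoxy)phenyl}-3-[3-methoxy-4-(methoxymethoxy)phenyl]prop-2-en-1-one | C=CCc1c(O)c(C(=O)/C=C/c2ccc(OCOC)c(OC)c2)c(OCOC)c(CCO[Si](C)(C)C(C)(C)C)c1OCOC
F10 | step 13 | (2S)-8-allyl-5,7-dihydroxy-2-(4-hydroxy-3-methoxyphenyl)-6-(2-hydroxyethyl)chroman-4-one | COc1cc([C@@H]2CC(=O)c3c(O)c(CCO)c(O)c(CC=C)c3O2)ccc1O
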